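## The problem

The target 23 is a depside: two hexasubstituted benzene rings joined by one aryl ester. Ring A is a methyl benzoate (C1 CO2Me, C2 Me, C3 Me, C4 O-acyl, C5 Me, C6 OMe). Ring B is the acyl half (C1′ carbonyl-bearing carbon, C2′ OH, C3′ CHO, C4′ OH, C5′ CHO, C6′ Me). There is no stereocentre, so the task is regiochemical: twelve substituents have to be placed without isomer mixtures. Ring B is orsellinic acid 16 lacking only two formyl groups and can be bought. Ring A has no purchasable counterpart, and its three methyl groups, two meta oxygens and ester cannot be set cleanly by substitution on a cresol or xylenol. The ester joins a phenol flanked by two methyl groups to an acid flanked by methyl and oxygen, so it is hard to form; once formed it is open to hydroxide, alkoxide and amines. The two aldehydes, each next to a free phenol, will not survive hydrogenation, oxidants or basic nucleophiles and should enter last. The key step rests on the resorcinol monoether pattern of ring A: the C4 oxygen and the C6 methoxy group sit meta across the C5 methyl, which is what a ketene carbonyl carbon (C4) and a 1-methoxyalkyne (C5, C6) deliver, while C2 and C3 come from a trisubstituted alkene and C1, para to the C4 oxygen, stays free for the ester.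

## Retrosynthesis

**23 to 21.** The C3′–CHO and C5′–CHO bonds are cut. In the dihydroxy depside 21 the only two ring CH positions of the whole molecule are the two that must carry formyl groups, so no regiochemical question arises. The aldehydes then appear after every reductive and basic operation. The forward reaction must substitute the same ring twice. This is reasonable because both sites are ortho or para to the C2′ oxygen, the C4′ oxygen and the C6′ methyl, while the ester and the first formyl equivalent are meta to the carbon attacked second.

**21 to 20 to 15 + 18.** The ester C(=O)–O bond to the C4 oxygen is cut, with the ring B hydroxyls carried as benzyl ethers in 20. This divides the molecule into two halves of similar size. The benzyl ethers prevent self-acylation of the acid and leave by hydrogenolysis, which touches nothing else in 20. The forward reaction must acylate a doubly flanked phenol (15) with a doubly flanked acid (18). That calls for a slim, very reactive acyl donor, which an electron-rich benzoic acid can provide as an acylium-like mixed anhydride. Ring A of 15 is fully substituted, so C-acylation there is excluded.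

**18 to 17 to 16.** Only protecting-group changes are involved: exhaustive benzylation of orsellinic acid 16 to 17 and saponification of the benzyl ester to 18. All carbons of ring B are bought.

**15 to 12 to 11.** The C1–CO2Me bond is cut. In phenol 11, C1 is the only ring CH and is para to the hydroxyl, so bromination to 12 has one possible site. Exchange of bromine for lithium then brings in the ester carbon directly at the ester oxidation level. A formylation–oxidation–esterification sequence would need three operations and an oxidation next to a free, electron-rich phenol. Direct para carboxylation of the phenolate is unreliable. The forward reaction asks that the aryllithium acylate only once, which its two ortho substituents favour.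

**11 to 3 + 6 (key disconnection).** Three ring bonds are cut: C4–C5, C6–C1 and C3–C4. Ring A falls apart into the diazo ketone 3 and the ynol ether 6, both five-atom, open-chain compounds. Five of the six substituents, including the free C4 hydroxyl and the finished C6 methoxy group, arrive in their final positions. The other partition of the ring, with an unpolarized dialkylalkyne as two-carbon partner, would give up the polarization that fixes the orientation. Aromatic substitution routes founder on meta oxygen placement. The forward cascade needs a clean Wolff rearrangement, a regioselective [2+2] addition and a six-electron ring closure.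

**3 to 1 and 6 to 4.** The diazo carbon–nitrogen bond of 3 is traced to the methyl group of the commercial enone 1 by diazo transfer. The methyl–alkyne bond of 6 is traced to methylation of the acetylide obtained from the chloroacetal 4. Both are one-flask operations.

## Roads not taken

**Alternative 1:** Here the C4′–O and C3′–CHO bonds of ring B are made late on the intact depside. Fluoride would release an aryne from the ortho-silyl aryl triflate A2. The carbonyl group of N,N-dimethylformamide A3 would add across it, and hydrolysis of the resulting aminal would give the salicylaldehyde A1.
- Merits: the neighbouring C2′ alkoxy group directs oxygen to the distal aryne carbon, so the hydroxyl/formyl pair is placed with certainty, and that formyl needs no electrophilic substitution.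
- Weak points: A2 is a heavily functionalized depside that costs several steps to make. The C4′ oxygen it installs is already present in 16. Fluoride and the basic by-products of aminal hydrolysis endanger the aryl ester. A1 still lacks the C5′ formyl group and carries a methoxymethyl ether, so an electrophilic formylation and a deprotection remain. Ring A is not addressed at all, so phenol 15 would be needed anyway.
- Comparison: the aryne route is superior only in guaranteeing one formyl position without a second substitution on the same ring. The chosen plan sets against this that both free positions of 21 are wanted, so one operation replaces a longer sequence.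

**Alternative 2:** Here ring B is built by cutting C1′–C2′ and C5′–C6′. The diene A6, 1-methoxy-1,3-bis(trimethylsilyloxy)buta-1,3-diene, would add across the triple bond of the ring A aryl but-2-ynoate A5. Loss of methanol and desilylation would give the resorcylate A4, which is the same compound as 21.
- Merits: the orientation is dependable, since the nucleophilic diene terminus bonds to the alkyne β-carbon. The hindered phenol 15 is acylated by a slim alkynoic acid instead of a di-ortho-substituted benzoic acid. No benzyl groups are needed, so A4 is reached from 15 in two operations against four on the ring B side of the chosen plan (steps 6 to 9).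
- Weak points: a β-methyl ynoate is a sluggish dienophile and needs heat that the silyl ketene acetal tolerates poorly. The aryl ester of A5 is an active ester that the ketene acetal carbon can attack directly. The sequence rebuilds a ring that is on the shelf as 16.
- Comparison: this road is shorter for ring B. The chosen plan sets against that four routine operations on a bought ring. Alternative 2 also leaves the real difficulty, ring A, untouched.

**Alternative 3:** Here ring A is cut at C2–C3 and C5–C6. The enolate of pentan-3-one A8 would displace methoxide from dimethyl 2-(1-methoxyethylidene)malonate A9. The α′-carbanion would then attack an ester carbonyl to give methyl 2,4-dihydroxy-3,5,6-trimethylbenzoate A7.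
- Merits: all six ring A substituents, the ester included, would be set in one operation from two cheap compounds. The chosen plan needs five steps (1 to 5) to reach 15. On paper this is the shortest road to ring A, and it avoids diazo compounds and photochemistry.
- Weak points: ketone enolates and alkoxyalkylidene malonates tend to close through oxygen to 2-pyranones. The β-carbon of A9 is tetrasubstituted and carries an acidic methyl group, so proton transfer can quench the enolate. The second enolization must occur at the α′ position of an already stabilized anion. A7 also emerges with both oxygens free, so the C4 hydroxyl would have to be acylated selectively and the chelated C6 hydroxyl methylated afterwards, in the presence of the depside ester.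
- Comparison: the chosen plan sets against this step economy a pericyclic cascade whose orientation is fixed by the polarity of its partners. It also delivers the C4 hydroxyl free and the C6 oxygen already methylated.

Key step: step 3

## Route

Remark on the chemistry: 1-methoxyprop-1-yne 6 is assumed not to be a stock item and is made in step 2. Commercial 1 is taken as the E isomer. The target has no stereocentre.

Step 1
Reactants: 1 (E)-3-methylpent-3-en-2-one
Product: 3 (E)-1-diazo-3-methylpent-3-en-2-one, via trifluoroacetyl diketone 2 (not isolated)
Conditions: LiN(SiMe3)2, THF, −78 °C; CF3CO2CH2CF3; aq. HCl; then MsN3, Et3N, H2O, MeCN, rt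
Reagents that add atoms: methanesulfonyl azide, CS(=O)(=O)N=[N+]=[N-]
Why: Kinetic deprotonation of the methyl ketone and Claisen-type trifluoroacetylation activate the α′ carbon as the 1,3-diketone 2. Regitz-type diazo transfer with loss of the trifluoroacetyl group (detrifluoroacetylative diazo transfer) then gives the diazo ketone without exposing the alkene to diazomethane.

Step 2
Reactants: 4 chloroacetaldehyde dimethyl acetal (2-chloro-1,1-dimethoxyethane)
Product: 6 1-methoxyprop-1-yne, via sodium methoxyacetylide 5 (not isolated)
Conditions: NaNH2 (3 equiv), liq. NH3, −33 °C; then MeI, −33 °C → rt; distillation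
Reagents that add atoms: iodomethane, CI
Why: Two eliminations (methanol, then HCl) give methoxyacetylene, which the third equivalent of amide holds as its sodium acetylide. SN2 methylation in the same flask is the standard entry to 1-alkoxyalk-1-ynes.

Step 3
Reactants: 3 (E)-1-diazo-3-methylpent-3-en-2-one, 6 1-methoxyprop-1-yne
Product: 11 3-methoxy-2,5,6-trimethylphenol, via vinylketene 7 (not isolated), via vinylcyclobutenone 8 (not isolated), via dienylketene 9 (not isolated), via cyclohexadienone 10 (not isolated)
Conditions: hν (254 nm, low-pressure Hg lamp, quartz), 6 (2 equiv), ClCH2CH2Cl, rt; then 80 °C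
Reagents that add atoms: none
Why: Photochemical Wolff rearrangement of 3 (loss of N2 and 1,2-shift of the alkenyl group) gives the vinylketene 7, whose ketene C=C adds the electron-rich alkyne 6 in a [2+2] cycloaddition to the 4-alkenylcyclobutenone 8, forming C4–C5 and C6–C1. Four-electron electrocyclic opening of 8, by light or on heating and reversible, gives the dienylketene 9; the rotamer with the alkenyl group turned inward is drained by six-electron electrocyclization between the ketene carbon and the terminal alkene carbon (C3–C4), and the dienone 10 tautomerizes to the phenol. Ring A is therefore closed by a thermal disrotatory 6π electrocyclization, a pericyclic 6-endo-type closure without ionic intermediates, and the four-membered ring of 8 is only a relay. The closest known reaction type is the Danheiser benzannulation in its diazo ketone (photo-Wolff) form with alkoxy- and siloxyalkynes. No stereocentre is created, since the sp3 carbons of 8 and 10 disappear on aromatization. The selectivity needed is the orientation of the [2+2] step, and it is secured by the polarization of the partners: the nucleophilic methyl-bearing carbon of the ynol ether bonds to the electrophilic ketene carbonyl carbon, which puts methyl at C5 and methoxy at C6 beside the new C4 hydroxyl and leaves C1 as the only CH. The E geometry of 1 keeps the terminal methyl group outside the closing termini of 9, and the excess of 6 keeps the ketene from being taken by phenol already formed.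

Step 4
Reactants: 11 3-methoxy-2,5,6-trimethylphenol
Product: 12 4-bromo-3-methoxy-2,5,6-trimethylphenol
Conditions: NBS, MeCN, 0 °C
Reagents that add atoms: N-bromosuccinimide, O=C1CCC(=O)N1Br
Why: Electrophilic aromatic bromination; the only ring CH (C1 of ring A) is para to the hydroxyl and ortho to the methoxy group, so there is one possible site.

Step 5
Reactants: 12 4-bromo-3-methoxy-2,5,6-trimethylphenol
Product: 15 methyl 4-hydroxy-2-methoxy-3,5,6-trimethylbenzoate, via dilithio phenolate 13 (not isolated), via aryl methyl carbonate 14 (not isolated)
Conditions: t-BuLi (3.1 equiv), THF, −78 °C; cannulated into ClCO2Me (excess), THF, −78 °C → rt; then K2CO3, MeOH, rt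
Reagents that add atoms: methyl chloroformate, COC(=O)Cl
Why: Deprotonation and bromine–lithium exchange (the third equivalent of t-BuLi destroys the tert-butyl bromide) give the O,C-dilithio species 13, which methyl chloroformate acylates at carbon and at oxygen; inverse addition and the two ortho substituents hold the aryllithium to a single addition. Methanolysis in the same flask cleaves the aryl carbonate of 14, while the hindered methyl benzoate can only exchange methoxide for methoxide.

Step 6
Reactants: 16 orsellinic acid (2,4-dihydroxy-6-methylbenzoic acid)
Product: 17 benzyl 2,4-bis(benzyloxy)-6-methylbenzoate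
Conditions: BnBr (3.5 equiv), K2CO3, DMF, rt → 60 °C
Reagents that add atoms: benzyl bromide, BrCc1ccccc1
Why: Williamson alkylation of the carboxylate and both phenoxides; the carboxylate reacts first at rt, which removes the risk of decarboxylation before the chelated C2′ hydroxyl is benzylated on warming.

Step 7
Reactants: 17 benzyl 2,4-bis(benzyloxy)-6-methylbenzoate
Product: 18 2,4-bis(benzyloxy)-6-methylbenzoic acid
Conditions: KOH, DMSO/H2O, 90 °C; then aq. HCl
Reagents that add atoms: potassium hydroxide, [K+].[OH-]
Why: Saponification of the hindered benzyl ester under forcing conditions; the benzyl aryl ethers are inert to hydroxide.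

Step 8
Reactants: 15 methyl 4-hydroxy-2-methoxy-3,5,6-trimethylbenzoate, 18 2,4-bis(benzyloxy)-6-methylbenzoic acid
Product: 20 3-methoxy-4-(methoxycarbonyl)-2,5,6-trimethylphenyl 2,4-bis(benzyloxy)-6-methylbenzoate, via mixed anhydride 19 (not isolated)
Conditions: 18, (CF3CO)2O, toluene, 0 °C; then 15, rt
Reagents that add atoms: none
Why: Trifluoroacetic anhydride esterification, the classical depside coupling; the electron-rich, di-ortho-substituted acid forms the mixed anhydride 19, which ionizes toward a linear acylium ion that the doubly flanked phenol oxygen of 15 can reach. Ring A has no free carbon, so only O-acylation is possible there.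

Step 9
Reactants: 20 3-methoxy-4-(methoxycarbonyl)-2,5,6-trimethylphenyl 2,4-bis(benzyloxy)-6-methylbenzoate
Product: 21 3-methoxy-4-(methoxycarbonyl)-2,5,6-trimethylphenyl 2,4-dihydroxy-6-methylbenzoate
Conditions: H2 (1 atm), 10% Pd/C, EtOAc, rt
Reagents that add atoms: none
Why: Hydrogenolysis of the two benzyl ethers; the aryl ester, the methyl ester and the methyl ether are inert, and no aldehyde is present yet.

Step 10
Reactants: 21 3-methoxy-4-(methoxycarbonyl)-2,5,6-trimethylphenyl 2,4-dihydroxy-6-methylbenzoate
Product: 23 3-methoxy-4-(methoxycarbonyl)-2,5,6-trimethylphenyl 3,5-diformyl-2,4-dihydroxy-6-methylbenzoate (target), via bis-chloroether adduct 22 (not isolated)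
Conditions: Cl2CHOMe (6 equiv), TiCl4 (8 equiv), CH2Cl2, 0 °C → rt; then ice/aq. HCl
Reagents that add atoms: dichloromethyl methyl ether, COC(Cl)Cl; water, O
Why: Double Rieche formylation; C3′ and C5′ are both ortho to the titanium-bound C4′ oxygen and ortho or para to the C2′ oxygen and the C6′ methyl, while the ester and the first chloro(methoxy)methyl group are meta to the carbon attacked next, so the ring should stay reactive for the second substitution. Ring A has no free position, and hydrolysis of the two α-chloro ethers of 22 on work-up gives the dialdehyde.

## Compound list

1 | (E)-3-methylpent-3-en-2-one | C/C=C(\C)C(C)=O | starting material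
2 | (E)-1,1,1-trifluoro-5-methylhept-5-ene-2,4-dione | C/C=C(\C)C(=O)CC(=O)C(F)(F)F | intermediate (not isolated)
3 | (E)-1-diazo-3-methylpent-3-en-2-one | C/C=C(\C)C(=O)C=[N+]=[N-] | intermediate
4 | chloroacetaldehyde dimethyl acetal (2-chloro-1,1-dimethoxyethane) | COC(CCl)OC | starting material
5 | sodium methoxyacetylide | [Na+].[C-]#COC | intermediate (not isolated)
6 | 1-methoxyprop-1-yne | COC#CC | intermediate
7 | (3E)-3-methylpenta-1,3-dien-1-one (vinylketene) | C/C=C(\C)C=C=O | intermediate (not isolated)
8 | 4-[(2E)-but-2-en-2-yl]-3-methoxy-2-methylcyclobut-2-en-1-one (racemic) | C/C=C(\C)C1C(OC)=C(C)C1=O | intermediate (not isolated)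
9 | (3E,5E)-3-methoxy-2,5-dimethylhepta-1,3,5-trien-1-one (dienylketene) | C/C=C(C)/C=C(OC)\C(C)=C=O | intermediate (not isolated)
10 | 3-methoxy-2,5,6-trimethylcyclohexa-2,4-dien-1-one (racemic) | CC1C(C)=CC(OC)=C(C)C1=O | intermediate (not isolated)
11 | 3-methoxy-2,5,6-trimethylphenol | COc1cc(C)c(C)c(O)c1C | intermediate
12 | 4-bromo-3-methoxy-2,5,6-trimethylphenol | COc1c(Br)c(C)c(C)c(O)c1C | intermediate
13 | lithium 4-lithio-3-methoxy-2,5,6-trimethylphenolate | [Li]Oc1c(C)c(C)c([Li])c(OC)c1C | intermediate (not isolated)
14 | methyl 2-methoxy-4-[(methoxycarbonyl)oxy]-3,5,6-trimethylbenzoate | COC(=O)Oc1c(C)c(C)c(C(=O)OC)c(OC)c1C | intermediate (not isolated)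
15 | methyl 4-hydroxy-2-methoxy-3,5,6-trimethylbenzoate | COC(=O)c1c(C)c(C)c(O)c(C)c1OC | intermediate
16 | orsellinic acid (2,4-dihydroxy-6-methylbenzoic acid) | Cc1cc(O)cc(O)c1C(=O)O | starting material
17 | benzyl 2,4-bis(benzyloxy)-6-methylbenzoate | Cc1cc(OCc2ccccc2)cc(OCc2ccccc2)c1C(=O)OCc1ccccc1 | intermediate
18 | 2,4-bis(benzyloxy)-6-methylbenzoic acid | Cc1cc(OCc2ccccc2)cc(OCc2ccccc2)c1C(=O)O | intermediate
19 | 2,4-bis(benzyloxy)-6-methylbenzoic trifluoroacetic anhydride | Cc1cc(OCc2ccccc2)cc(OCc2ccccc2)c1C(=O)OC(=O)C(F)(F)F | intermediate (not isolated)
20 | 3-methoxy-4-(methoxycarbonyl)-2,5,6-trimethylphenyl 2,4-bis(benzyloxy)-6-methylbenzoate | COC(=O)c1c(C)c(C)c(OC(=O)c2c(C)cc(OCc3ccccc3)cc2OCc2ccccc2)c(C)c1OC | intermediate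
21 | 3-methoxy-4-(methoxycarbonyl)-2,5,6-trimethylphenyl 2,4-dihydroxy-6-methylbenzoate | COC(=O)c1c(C)c(C)c(OC(=O)c2c(C)cc(O)cc2O)c(C)c1OC | intermediate
22 | 3-methoxy-4-(methoxycarbonyl)-2,5,6-trimethylphenyl 3,5-bis[chloro(methoxy)methyl]-2,4-dihydroxy-6-methylbenzoate (titanium-bound, stereoisomer mixture) | COC(=O)c1c(C)c(C)c(OC(=O)c2c(C)c(C(Cl)OC)c(O)c(C(Cl)OC)c2O)c(C)c1OC | intermediate (not isolated)
23 | 3-methoxy-4-(methoxycarbonyl)-2,5,6-trimethylphenyl 3,5-diformyl-2,4-dihydroxy-6-methylbenzoate | COC(=O)c1c(C)c(C)c(OC(=O)c2c(C)c(C=O)c(O)c(C=O)c2O)c(C)c1OC | target

## Step count and risks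

Total: 10 steps. Longest linear sequence: 7 steps (steps 1, 3, 4, 5, 8, 9, 10, from 1 to 23). The ring B branch (steps 6 and 7) and the alkyne branch (step 2) join it.

**Step 3 (key step).** The most likely failure is diversion of the vinylketene: acylation of the phenol already formed, or self-condensation once the volatile alkyne is depleted. Light absorption by the accumulating aromatic product can also stall the Wolff rearrangement. The fallback drops the diazo ketone and the lamp and uses the thermal cyclobutenone form of the benzannulation. It sets out from 6. N,N-Dimethylpropanamide is activated with Tf2O and 2,4,6-collidine in the presence of propyne (keteniminium [2+2] cycloaddition), and the adduct is hydrolysed to 3,4-dimethylcyclobut-2-en-1-one F1. Heating F1 with 6 in toluene at 80–110 °C opens the ring to the same vinylketene 7 and proceeds through 8, 9 and 10. The fallback returns to the route at 11.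

**Step 10.** The second substitution may stall, because titanium chelation of the first carbonyl equivalent lowers the reactivity of the ring. Prolonged exposure to the Lewis acid may also cleave the C6 methyl ether or the aryl ester. The fallback formylates before the ester is made and sets out from 16.
- Selective carboxylate alkylation (BnBr, KHCO3, DMF) gives benzyl 2,4-dihydroxy-6-methylbenzoate F2.
- A Duff reaction (hexamethylenetetramine, CF3CO2H, reflux; aq. HCl), which has no depside to endanger, gives benzyl 3,5-diformyl-2,4-dihydroxy-6-methylbenzoate F3.
- Brief hydrogenolysis (H2, Pd/C, EtOAc) gives 3,5-diformyl-2,4-dihydroxy-6-methylbenzoic acid F4, whose hydroxyls are tied up in hydrogen bonds to the carbonyl groups.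
- Carbodiimide condensation of F4 with 15 (DCC, toluene/Et2O) returns to the route at 23.

**Step 8.** O-acylation may be slow because both partners are hindered. The acylium ion may then C-acylate ring B of a second molecule of 18 or lose the ortho benzyl group. The fallback replaces acid-mediated acylium capture by acyl transfer to a phenolate and sets out from 18. Oxalyl chloride and catalytic DMF in CH2Cl2 give 2,4-bis(benzyloxy)-6-methylbenzoyl chloride F5. Phenol 15 is converted with NaH in THF into sodium 3-methoxy-4-(methoxycarbonyl)-2,5,6-trimethylphenolate F6. The two are combined at reflux, and the fallback returns at 20.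

**Step 5.** Exchange on the poorly soluble lithium phenolate may be incomplete, the aryllithium may be protonated, or a second addition to the new ester may occur. The fallback masks the phenol first and sets out from 12. Benzylation (BnBr, K2CO3, DMF) gives 1-(benzyloxy)-4-bromo-3-methoxy-2,5,6-trimethylbenzene F7. Exchange with n-BuLi (THF, −78 °C) and trapping with methyl chloroformate give methyl 4-(benzyloxy)-2-methoxy-3,5,6-trimethylbenzoate F8. Hydrogenolysis (H2, Pd/C) returns to the route at 15.

## Further compounds

F1 | step 3 | 3,4-dimethylcyclobut-2-en-1-one | CC1C(C)=CC1=O
F2 | step 10 | benzyl 2,4-dihydroxy-6-methylbenzoate | Cc1cc(O)cc(O)c1C(=O)OCc1ccccc1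
F3 | step 10 | benzyl 3,5-diformyl-2,4-dihydroxy-6-methylbenzoate | Cc1c(C=O)c(O)c(C=O)c(O)c1C(=O)OCc1ccccc1
F4 | step 10 | 3,5-diformyl-2,4-dihydroxy-6-methylbenzoic acid | Cc1c(C=O)c(O)c(C=O)c(O)c1C(=O)O
F5 | step 8 | 2,4-bis(benzyloxy)-6-methylbenzoyl chloride | Cc1cc(OCc2ccccc2)cc(OCc2ccccc2)c1C(Cl)=O
F6 | step 8 | sodium 3-methoxy-4-(methoxycarbonyl)-2,5,6-trimethylphenolate | COC(=O)c1c(C)c(C)c([O-])c(C)c1OC.[Na+]
F7 | step 5 | 1-(benzyloxy)-4-bromo-3-methoxy-2,5,6-trimethylbenzene | COc1c(Br)c(C)c(C)c(OCc2ccccc2)c1C
F8 | step 5 | methyl 4-(benzyloxy)-2-methoxy-3,5,6-trimethylbenzoate | COC(=O)c1c(C)c(C)c(OCc2ccccc2)c(C)c1OC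
A1 | alternative 1 | 3-methoxy-4-(methoxycarbonyl)-2,5,6-trimethylphenyl 3-formyl-4-hydroxy-2-(methoxymethoxy)-6-methylbenzoate | Cc1cc(O)c(C=O)c(OCOC)c1C(=O)Oc1c(C)c(C)c(C(=O)OC)c(OC)c1C
A2 | alternative 1 | 3-methoxy-4-(methoxycarbonyl)-2,5,6-trimethylphenyl 2-(methoxymethoxy)-6-methyl-4-{[(trifluoromethyl)sulfonyl]oxy}-3-(trimethylsilyl)benzoate | Cc1cc(OS(=O)(=O)C(F)(F)F)c([Si](C)(C)C)c(OCOC)c1C(=O)Oc1c(C)c(C)c(C(=O)OC)c(OC)c1C
A3 | alternative 1 | N,N-dimethylformamide | CN(C)C=O
A4 | alternative 2 | 3-methoxy-4-(methoxycarbonyl)-2,5,6-trimethylphenyl 2,4-dihydroxy-6-methylbenzoate | Cc1cc(O)cc(O)c1C(=O)Oc1c(C)c(C)c(C(=O)OC)c(OC)c1C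
A5 | alternative 2 | 3-methoxy-4-(methoxycarbonyl)-2,5,6-trimethylphenyl but-2-ynoate | CC#CC(=O)Oc1c(C)c(C)c(C(=O)OC)c(OC)c1C
A6 | alternative 2 | 1-methoxy-1,3-bis(trimethylsilyloxy)buta-1,3-diene | COC(O[Si](C)(C)C)=CC(=C)O[Si](C)(C)C
A7 | alternative 3 | methyl 2,4-dihydroxy-3,5,6-trimethylbenzoate | COC(=O)c1c(C)c(C)c(O)c(C)c1O
A8 | alternative 3 | pentan-3-one | CCC(=O)CC
A9 | alternative 3 | dimethyl 2-(1-methoxyethylidene)malonate | COC(C)=C(C(=O)OC)C(=O)OC
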